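**Plan**

Cuts: first the aryl–acyl bond C1'–C(=O) between ring A and the ketone carbon, which gives 2,4-diprenylresorcinol and an activated (S)-4-hydroxyphenyllactic acid. Next come the two aryl–CH2 bonds of the prenyl groups (C3', C5'), which lead back to resorcinol, and the C-α–O bond goes back to the C–N bond of L-tyrosine.
Enabling feature: ring A is a resorcinol (O-2', O-4') in which C1' is the only free carbon ortho to one hydroxyl and para to the other (C6'–H is meta to both). Its sequence acyl/OH/C-chain/OH on C1'–C4' repeats that of 2,4-diacetylphloroglucinol, the native product of the cofactor-free C-acyltransferases.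
Forward: resorcinol → bis-MOM ether → two directed ortho metalation/prenylation cycles (C2, then C4) → free diol 7. L-tyrosine → hydroxy acid 11 → S-ethyl thioester 13. Compounds 7 and 13 are joined unprotected in the last step by an enzymatic Friedel–Crafts acylation, and no ring is formed in the route.
Stereochemistry: the only stereocentre, C-α (S), comes from L-tyrosine by diazotisation with net retention (double inversion) and afterwards meets only near-neutral conditions.
Helpers: the MOM groups (directing and protecting) leave in step 4, and the ethylthio activating group leaves in the key step itself.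

Key step: step 7

Numbering: ring A of the target is C1'–C6' (C1' bears the ketone) and C-α is the carbinol carbon. In arenes 2–7 the oxygens sit on C1 and C3.
Assumption: an acyltransferase variant that takes both 7 and 13 is taken to be accessible by screening a focused active-site library. No other step depends on this.

**Step 1**
Reactants: 1 resorcinol
Product: 2 1,3-bis(methoxymethoxy)benzene
Conditions: MOMCl, i-Pr2NEt, CH2Cl2, 0 °C → rt
Reagents that add atoms: chloromethyl methyl ether (MOMCl), COCCl
Why: Williamson-type O-alkylation of both phenols with the reactive chloromethyl ether should be clean, and the OMOM groups serve as protecting groups and as directing groups for steps 2 and 3.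

**Step 2**
Reactants: 2 1,3-bis(methoxymethoxy)benzene
Product: 4 1,3-bis(methoxymethoxy)-2-(3-methylbut-2-en-1-yl)benzene, via 2-lithio arene 3 (not isolated)
Conditions: n-BuLi, TMEDA, THF, 0 °C → rt; prenyl bromide, −78 °C → rt
Reagents that add atoms: prenyl bromide (1-bromo-3-methylbut-2-ene), CC(C)=CCBr
Why: Directed ortho metalation should take place at C2 because this C–H lies between two coordinating OMOM groups, and SN2 alkylation of the aryllithium with the primary allylic bromide should give the linear prenyl group.

**Step 3**
Reactants: 4 1,3-bis(methoxymethoxy)-2-(3-methylbut-2-en-1-yl)benzene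
Product: 6 1,3-bis(methoxymethoxy)-2,4-bis(3-methylbut-2-en-1-yl)benzene, via 4-lithio arene 5 (not isolated)
Conditions: n-BuLi, TMEDA, THF, 0 °C; prenyl bromide, −78 °C → rt
Reagents that add atoms: prenyl bromide (1-bromo-3-methylbut-2-ene), CC(C)=CCBr
Why: A second directed ortho metalation can only go to the two symmetry-equivalent positions ortho to an OMOM group (C4/C6 of 4), so that SN2 alkylation with prenyl bromide should give a single regioisomer.

**Step 4**
Reactants: 6 1,3-bis(methoxymethoxy)-2,4-bis(3-methylbut-2-en-1-yl)benzene
Product: 7 2,4-bis(3-methylbut-2-en-1-yl)benzene-1,3-diol (2,4-diprenylresorcinol)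
Conditions: conc. HCl (cat.), MeOH, 40 °C, stopped at full conversion
Reagents that add atoms: none
Why: Acid-catalysed transacetalisation to methanol cleaves aryl MOM ethers much faster than dilute methanolic acid protonates a trisubstituted alkene, a selectivity with broad precedent in o-prenylphenol chemistry.

**Step 5**
Reactants: 8 L-tyrosine
Product: 11 (S)-2-hydroxy-3-(4-hydroxyphenyl)propanoic acid, via diazonium carboxylate 9 (not isolated), via alpha-lactone 10 (not isolated)
Conditions: NaNO2 (slow addition), aq. H2SO4, 0 °C → rt
Reagents that add atoms: water, O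
Why: Diazotisation of the α-amino acid, carboxylate participation to the α-lactone 10 (first inversion) and opening by water at C-α (second inversion) should give the α-hydroxy acid with net retention, so that the (S) centre of L-tyrosine becomes the (S) centre of the target.

**Step 6**
Reactants: 11 (S)-2-hydroxy-3-(4-hydroxyphenyl)propanoic acid
Product: 13 S-ethyl (S)-2-hydroxy-3-(4-hydroxyphenyl)propanethioate, via benzotriazolyl ester 12 (not isolated)
Conditions: EtSH (excess), DCC, HOBt, i-Pr2NEt (cat.), THF, 0 °C → rt
Reagents that add atoms: ethanethiol, CCS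
Why: Carbodiimide/HOBt thioesterification should be chemoselective because the excess thiol is far more nucleophilic than the secondary alcohol or the phenol when no DMAP-type catalyst is present, any aryl ester formed is itself thiolysed, and an α-hydroxy acid has no oxazolone path to racemisation.

**Step 7**
Reactants: 7 2,4-diprenylresorcinol; 13 S-ethyl (S)-2-hydroxy-3-(4-hydroxyphenyl)propanethioate
Product: 15 lespeflorin C6, via cyclohexadienone tautomer 14 (not isolated)
Conditions: cofactor-free C-acyltransferase of the PhlABC type (engineered variant, E. coli cell-free extract), KPi buffer pH 7.5, DMSO (15 vol %), 30 °C, 13 fed in portions, N2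
Reagents that add atoms: none
Why: Proposed new method: thioester 13 should first acylate the active-site cysteine (transthioesterification, loss of EtSH), then C6 of the bound and hydrogen-bond-activated resorcinol 7 attacks this acyl-enzyme thioester to give the cyclohexadienone 14, which tautomerises to the internally hydrogen-bonded o-hydroxyaryl ketone 15. The closest known reaction type is the biocatalytic Friedel–Crafts C-acylation of resorcinols with thioester or aryl ester donors by the same cofactor-free enzyme class, of which variants with an opened acyl pocket take bulkier donors; new are the α-hydroxy-β-arylpropanoyl donor and the doubly prenylated acceptor, so that a focused library around both pockets has to be screened. Fit is argued from the native product 2,4-diacetylphloroglucinol, a pentasubstituted ring whose acyl/OH/C-chain/OH sequence is repeated on C1'–C4' of 15, with the C3' prenyl group in the place of the second acetyl group. No ring is closed and no lasting stereocentre is made (the sp3 ring carbon of 14 is lost on tautomerisation), while C-α enters as (S) with 13 and should stay so because it is not part of the reacting centres and the medium is near neutral. Site selectivity is secured by the substrate, since C6 of 7 is the only free carbon ortho to one hydroxyl and para to the other (C5 is meta to both) and the monophenol ring of the donor lacks the 1,3-diol motif that the enzyme needs in an acceptor. C- over O-acylation on fully unprotected partners, without the Lewis or Brønsted acid that would close the o-prenylphenols to chromans and without the base that would enolise the α-ketol, is the selectivity that the step needs and that the enzyme pocket, not a small reagent, should supply.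

**Compound list**

1 | resorcinol | Oc1cccc(O)c1 | starting material
2 | 1,3-bis(methoxymethoxy)benzene | COCOc1cccc(OCOC)c1 | intermediate
3 | [2,6-bis(methoxymethoxy)phenyl]lithium | [Li]c1c(OCOC)cccc1OCOC | intermediate
4 | 1,3-bis(methoxymethoxy)-2-(3-methylbut-2-en-1-yl)benzene | CC(C)=CCc1c(OCOC)cccc1OCOC | intermediate
5 | [2,4-bis(methoxymethoxy)-3-(3-methylbut-2-en-1-yl)phenyl]lithium | [Li]c1ccc(OCOC)c(CC=C(C)C)c1OCOC | intermediate
6 | 1,3-bis(methoxymethoxy)-2,4-bis(3-methylbut-2-en-1-yl)benzene | CC(C)=CCc1ccc(OCOC)c(CC=C(C)C)c1OCOC | intermediate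
7 | 2,4-bis(3-methylbut-2-en-1-yl)benzene-1,3-diol | CC(C)=CCc1ccc(O)c(CC=C(C)C)c1O | intermediate
8 | L-tyrosine, (S) | N[C@@H](Cc1ccc(O)cc1)C(=O)O | starting material
9 | (S)-2-diazonio-3-(4-hydroxyphenyl)propanoate | N#[N+][C@@H](Cc1ccc(O)cc1)C(=O)[O-] | intermediate
10 | (R)-3-(4-hydroxybenzyl)oxiran-2-one (α-lactone) | O=C1O[C@@H]1Cc2ccc(O)cc2 | intermediate
11 | (S)-2-hydroxy-3-(4-hydroxyphenyl)propanoic acid | O=C(O)[C@@H](O)Cc1ccc(O)cc1 | intermediate
12 | benzotriazol-1-yl (S)-2-hydroxy-3-(4-hydroxyphenyl)propanoate | O=C(On1nnc2ccccc12)[C@@H](O)Cc1ccc(O)cc1 | intermediate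
13 | S-ethyl (S)-2-hydroxy-3-(4-hydroxyphenyl)propanethioate | CCSC(=O)[C@@H](O)Cc1ccc(O)cc1 | intermediate
14 | 6-acylcyclohexa-2,4-dien-1-one tautomer of the target, (S) at C-α, ring sp3 carbon undefined | CC(C)=CCC1=CC(C(=O)[C@@H](O)Cc2ccc(O)cc2)C(=O)C(CC=C(C)C)=C1O | intermediate
15 | lespeflorin C6, (S)-1-[2,4-dihydroxy-3,5-bis(3-methylbut-2-en-1-yl)phenyl]-2-hydroxy-3-(4-hydroxyphenyl)propan-1-one | CC(C)=CCc1cc(C(=O)[C@@H](O)Cc2ccc(O)cc2)c(O)c(CC=C(C)C)c1O | target

**Step count**

Total step count: 7. Longest linear sequence: 5 (steps 1, 2, 3, 4, 7). The second branch has 3 steps (5, 6, 7).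

**Steps most likely to fail**

1. **Step 7.** The bulky acceptor or the α-hydroxyacyl donor may fail to bind productively even after screening. Hydrolysis of the thioester would then outrun C–C bond formation.
   - The fallback is an aryl-metal acylation in protected form, which is known chemistry. It sets out from 11 and 6 and comes back at 15.
   - Acid 11 is coupled with N,O-dimethylhydroxylamine hydrochloride (EDC, HOBt, N-methylmorpholine, CH2Cl2) to the Weinreb amide F1.
   - Both hydroxyl groups are silylated (TBSCl, imidazole, DMF) to the bis-TBS ether F2.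
   - Arene 6 is metalated a third time (n-BuLi, TMEDA, THF, 0 °C) at its last position ortho to an OMOM group to the aryllithium F3, which is added to F2 at −78 °C.
   - The chelated tetrahedral adduct should stop over-addition and keep C-α from enolisation. An NH4Cl quench should give the protected ketone F4.
   - Buffered fluoride (TBAF, AcOH, THF, 0 °C) should give the bis-MOM ketol F5, and HCl in MeOH as in step 4 should give 15.

2. **Step 3.** Deprotonation of the doubly activated benzylic–allylic CH2 of the first prenyl group may compete with ring metalation, or metalation may stay incomplete.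
   - The fallback delivers the second prenyl group sigmatropically instead of by metalation. It sets out from 4 and comes back at 7, so it also passes by step 4.
   - The MOM groups of 4 are removed (HCl, MeOH) to 2-prenylresorcinol F6.
   - One hydroxyl is converted into the 1,1-dimethylallyl ether F7 by Pd(0)-catalysed decarboxylative O-allylation with tert-butyl 2-methylbut-3-en-2-yl carbonate (Pd(PPh3)4, THF, 0 °C).
   - An aromatic Claisen rearrangement (N,N-diethylaniline or toluene, 110–130 °C) can rearomatise only after migration to the free ortho carbon C4, because C2 is blocked.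
   - The rearrangement delivers the allyl unit with inversion as a linear prenyl group, which gives 7.

3. **Step 4.** Acid-induced cyclisation of the freed phenols onto the neighbouring prenyl double bonds (chroman formation) may set in before both acetals are gone.
   - The fallback uses a fluoride-triggered release instead of an acid-triggered one, which needs another directing and protecting group from the start. It sets out from 1 and comes back at 7.
   - Resorcinol is converted (SEMCl, i-Pr2NEt, CH2Cl2) into the bis-SEM ether F8.
   - Directed ortho metalation (n-BuLi, TMEDA, THF) gives the 2-lithio arene F9, and prenyl bromide gives the 2-prenyl bis-SEM ether F10.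
   - A second metalation gives the 4-lithio arene F11, and prenyl bromide gives the 2,4-diprenyl bis-SEM ether F12.
   - TBAF in THF–DMPU at 60 °C, in the presence of a formaldehyde scavenger, should fragment both SEM groups under non-acidic conditions to 7.

**Further compounds**

F1 | step 7 | (S)-2-hydroxy-3-(4-hydroxyphenyl)-N-methoxy-N-methylpropanamide | CON(C)C(=O)[C@@H](O)Cc1ccc(O)cc1
F2 | step 7 | (S)-2-(tert-butyldimethylsilyloxy)-3-[4-(tert-butyldimethylsilyloxy)phenyl]-N-methoxy-N-methylpropanamide | CON(C)C(=O)[C@@H](O[Si](C)(C)C(C)(C)C)Cc1ccc(O[Si](C)(C)C(C)(C)C)cc1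
F3 | step 7 | [2,4-bis(methoxymethoxy)-3,5-bis(3-methylbut-2-en-1-yl)phenyl]lithium | [Li]c1cc(CC=C(C)C)c(OCOC)c(CC=C(C)C)c1OCOC
F4 | step 7 | (S)-1-[2,4-bis(methoxymethoxy)-3,5-bis(3-methylbut-2-en-1-yl)phenyl]-2-(tert-butyldimethylsilyloxy)-3-[4-(tert-butyldimethylsilyloxy)phenyl]propan-1-one | CC(C)=CCc1cc(C(=O)[C@@H](O[Si](C)(C)C(C)(C)C)Cc2ccc(O[Si](C)(C)C(C)(C)C)cc2)c(OCOC)c(CC=C(C)C)c1OCOC
F5 | step 7 | (S)-1-[2,4-bis(methoxymethoxy)-3,5-bis(3-methylbut-2-en-1-yl)phenyl]-2-hydroxy-3-(4-hydroxyphenyl)propan-1-one | CC(C)=CCc1cc(C(=O)[C@@H](O)Cc2ccc(O)cc2)c(OCOC)c(CC=C(C)C)c1OCOC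
F6 | step 3 | 2-(3-methylbut-2-en-1-yl)benzene-1,3-diol | CC(C)=CCc1c(O)cccc1O
F7 | step 3 | 3-[(2-methylbut-3-en-2-yl)oxy]-2-(3-methylbut-2-en-1-yl)phenol | C=CC(C)(C)Oc1cccc(O)c1CC=C(C)C
F8 | step 4 | 1,3-bis{[2-(trimethylsilyl)ethoxy]methoxy}benzene | C[Si](C)(C)CCOCOc1cccc(OCOCC[Si](C)(C)C)c1
F9 | step 4 | (2,6-bis{[2-(trimethylsilyl)ethoxy]methoxy}phenyl)lithium | [Li]c1c(OCOCC[Si](C)(C)C)cccc1OCOCC[Si](C)(C)C
F10 | step 4 | 2-(3-methylbut-2-en-1-yl)-1,3-bis{[2-(trimethylsilyl)ethoxy]methoxy}benzene | CC(C)=CCc1c(OCOCC[Si](C)(C)C)cccc1OCOCC[Si](C)(C)C
F11 | step 4 | [3-(3-methylbut-2-en-1-yl)-2,4-bis{[2-(trimethylsilyl)ethoxy]methoxy}phenyl]lithium | [Li]c1ccc(OCOCC[Si](C)(C)C)c(CC=C(C)C)c1OCOCC[Si](C)(C)C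
F12 | step 4 | 2,4-bis(3-methylbut-2-en-1-yl)-1,3-bis{[2-(trimethylsilyl)ethoxy]methoxy}benzene | CC(C)=CCc1ccc(OCOCC[Si](C)(C)C)c(CC=C(C)C)c1OCOCC[Si](C)(C)C
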